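## Structural features

The target is a 3,5,6,7-tetrahydro-1-benzofuran-4(2H)-one: a 2,3-dihydrofuran and a cyclohexenone share the C3a=C7a double bond, so that O1–C7a=C3a–C4=O is a cyclic vinylogous ester. C5, next to the C4 carbonyl, carries a secondary hydroxyl; this α-ketol can epimerise through its enol and is cut off from every other stereocentre by the planar enone. C2 bears the side chain through the tertiary carbinol C1′, so C2 and C1′ are adjacent stereocentres. Two methylenes further on stands a second adjacent pair, the secondary carbinol C4′ and the tertiary carbinol C5′ in an anti relationship, followed by a 4-methylpent-3-enyl end. Fragile groups are the vinylogous ester (hydrolysis or alkoxy exchange in acid, 1,2-addition of organometallics), the α-ketol, the two tertiary carbinols near a trisubstituted alkene (dehydration or ether formation in acid, electrophilic oxidants), and C2–H whenever C1′ is a carbonyl. The real difficulty is that the three stereochemical islands (C2/C1′, C4′/C5′, C5) cannot pass information to one another, and that the dihydrofuran must be closed with C2 defined. The key step uses the fact that C2 is bonded to O1, to the C3 methylene and to a carbon (C1′) that can be at carboxyl level. C2 can therefore arrive as a one-carbon carbonyl-stabilised ylide that bridges the two ends of the oxa-diene O=C7a–C3a=C3 of a 2-methylene-1,3-dione, closing the dihydrofuran ring and fixing C2 in one operation.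

## Logic of the disconnections

**28 to 27.** The O–Si bond at C1′ and the two acetal C–O bonds at C4′ and C5′ are cut. Only unmasking is left for the end, so the four hydroxyls never meet bases or organometallics. The forward step needs an acid that cleaves a tertiary silyl ether and a hindered acetal but spares the vinylogous ester, the α-ketol, the tertiary carbinols and the alkene.

**27 to 25.** The C5–O bond is cut. C5 is the α′ carbon of the C4 carbonyl and the only ring position that can be deprotonated kinetically. A symmetrical dione precursor could not carry this oxygen without a regiochemical ambiguity at ring closure. The ring loses its isolated stereocentre. The forward step needs enolisation at C5 and not at C7, an oxidant that ignores the alkene, and reagent-controlled face selection, since no stereocentre is near.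

**25 to 24 to 23.** The O–Si bond and then the C1′–CH3 bond are cut. Methyl is the simplest carbon nucleophile, and delivering it to a ketone flanked by C2 makes C2 the control element for C1′. The forward addition must follow the non-chelated (Felkin–Anh) mode, must choose the ketone over the C4 carbonyl, and must not enolise toward C2.

**23 to 21.** The C2′–C3′ single bond is taken back to a triple bond conjugated with the C1′ ketone. The nucleophile of the next cut is then an acetylide, which comes from an aldehyde in one operation and is weakly basic, whereas an sp3 organolithium would need a longer route and a stronger base. The forward step must saturate only the activated alkyne.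

**21 to 12 and 18.** The C1′–C2′ bond is cut. The molecule falls into two halves of similar size, each with its own stereocentres, and C1′ is already at acyl level in 12. The forward step must stop after one addition, prefer the amide to the C4 carbonyl, and leave C2 untouched.

**12 to 5 and 6, with 7 (key step).** The O1–C2 and C2–C3 bonds are cut. The bicycle and its stereocentre then come from two achiral components and a recoverable chiral amine. The skeletons of 5 and 6 are kept. The plan is tightened in two ways: 6 is fully quaternised to 8 before base and 5 meet, so that neither free bromide nor sulfinate alkylation interferes, and 5 is fed slowly so that 10 stays dilute. The forward step needs ylide addition faster than self-condensation of 10, O-closure rather than C-closure, and face control by the ammonium group.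

**5 to 1, 2 and 3.** The C3–C3a bond and the C3–S bond are cut. 5 stores the unstable 10 as a bench-stable solid from which base releases it on demand. The forward step runs through 4 and needs 3 to capture the electrophile that acid generates from 4 faster than a second molecule of 1 does.

**18 to 17 to 16.** The acetal bonds and then the C5′–OH bond are cut. The anti relationship of C4′ and C5′ cannot come from syn-dihydroxylation of the E-alkene of 13. It does come from the trans-epoxide by inversion at one carbon. Water must attack only the tertiary carbon and only from the rear.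

**16 to 15 to 14 to 13.** The C2′≡C3′ bond (one-carbon homologation), the aldehyde oxidation level and the two epoxide C–O bonds are removed in turn. 13 already holds C3′ to C9′ with the E-alkene, and its allylic hydroxyl singles out the proximal alkene for epoxidation. The forward steps need the D-tartrate series for the (2R,3R)-epoxide and an oxidation and homologation that leave the epoxide closed.

## Other disconnections considered

**Alternative 1:** The cut goes through both rings at once, at O1–C7a and C3a–C4, and leads to the open-chain alkynyl hydroxy aldehyde A1. In A1 the C3a≡C7a triple bond lies between the C2 carbinol and the C4 aldehyde. In the forward step Ph3PAuNTf2 (monovalent gold) activates the alkyne, the C2 hydroxyl adds 5-endo-dig at C7a, and the enol ether carbon C3a then attacks the aldehyde in a Prins-type closure to give carbinol A2, which must be oxidised at C4.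
- In favour: both rings form in one operation. All five stereocentres, C5 included, are set on acyclic intermediates by reagent-controlled reactions. On this point the alternative is better than the chosen plan, whose late enolate hydroxylation (step 12) is its weakest stereochemical link.
- Against: A1 carries five stereocentres and three kinds of protecting group and needs a long linear synthesis. Its α-silyloxy aldehyde can epimerise at C5. The cationic gold catalyst must choose the alkyne over the trisubstituted alkene and must not ionise the acetal. The C4 carbinol needs a separate oxidation next to C5.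
- Comparison: structurally the alternative builds the bicycle last on a finished chain, whereas the chosen plan builds it first as the small amide 12. Mechanistically it is π-acid catalysis with an enol ether–aldehyde addition, a cascade type with at least as much precedent as the ylide annulation. In step economy it should be clearly longer because of the route to A1.

**Alternative 2:** The cut is at C3–C3a and O1–C7a and divides the target into 1 and the complete side-chain aldehyde A3, in which C3 is the formyl carbon bonded directly to C2 and both diol pairs are acetonides. In the forward step proline-catalysed Knoevenagel condensation with in situ hydride transfer from a Hantzsch dihydropyridine gives the 2-alkyl dione. Aqueous acid in the same flask then removes the acetonides and condenses the C2 hydroxyl with the C7a carbonyl to give A4.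
- In favour: the union is very convergent, the three-component reductive alkylation of cyclic 1,3-diones is well established, and no organometallic reagent meets the vinylogous ester. C2 and C1′ can both be set in the chain by reagent control. On this point the alternative is better than the substrate-controlled addition of step 10.
- Against: A3 carries four stereocentres in two protected diols beside a trisubstituted alkene, so the effort moves into a long fragment synthesis in which several similar alkenes of a terpenoid precursor must be told apart. Its α-alkoxy aldehyde can epimerise at C2 under amine catalysis. The cyclodehydration must pick the secondary C2 hydroxyl (five-membered ring) over the tertiary C1′ hydroxyl (six-membered ring), in acid strong enough to cleave two acetals next to two tertiary carbinols and an alkene. A4 still lacks the C5 hydroxyl, which would have to be added to a tetraol after reprotection, so the C5 problem is equal at best.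
- Comparison: structurally it forms the same dihydrofuran ring but by C–O condensation at C7a, not by displacement at C2. Mechanistically it is iminium/enamine organocatalysis followed by acid catalysis, all known. In step economy the key operation is shorter, but the whole route is unlikely to be.

**Alternative 3:** The cut is at O1–C2 alone, in the sense of a vinylcyclopropane-to-dihydrofuran ring expansion. The precursor is the racemic spiro vinylcyclopropane A5, which should be reachable in one operation from 1 by double C-alkylation with a but-2-ene-1,4-diyl bis-electrophile, provided that closure at carbon can be made to beat direct closure at oxygen. In the forward step zerovalent palladium (Pd2(dba)3 with a chiral diphosphine) opens the activated C2–C3a bond to a π-allyl palladium/dione enolate zwitterion. The diastereomeric allyl complexes interconvert faster than they close, and the enolate oxygen attacks the substituted allyl terminus to give A6.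
- In favour: the chiral source is catalytic and the substrate is close to commercial materials. The ring expansion and the related allylic O-alkylation of cyclic diones have close precedent, so on precedent and on use of chiral material the alternative is better than the chosen key step. It closes the same ring at the same bond and sets the same stereocentre, so it is equal there.
- Against: C2 ends with a vinyl group, whose carbon must still be raised to the acyl level that C1′ already has in 12. Raising it would take ozonolysis, chain addition and re-oxidation, or a Wacker oxidation of uncertain regiochemistry next to the allylic oxygen followed by chain addition in the reversed order. This costs two to three extra steps and passes through an α-alkoxy aldehyde or methyl ketone more prone to epimerise at C2 than amide 12. The branched closure must also beat the linear seven-membered one.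
- Comparison: mechanistically both plans close O1–C2 by enolate oxygen attack on an electrophilic C2, here on a metal-bound allyl and there on an ammonium-bearing carbon. Step economy is similar before the key step and worse after it.

Key step: step 2

Assumptions (remarks on the chemistry):
- The face selectivity in step 2 comes from the cinchona-derived ammonium group; the route is written for whichever pseudoenantiomeric amine 7 gives the (2S) series.
- (+)-(Camphorsulfonyl)oxaziridine is taken to give (5R) on the cyclic enolate 26; the (−)-enantiomer is equally available if a trial shows the opposite sense.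
- 7 is treated as a purchasable reagent; otherwise it is made in one step from the parent alkaloid (NaH, MeI).

## Route

Step 1
Reactants: 1 cyclohexane-1,3-dione; 2 formaldehyde (37% aqueous); 3 sodium 4-methylbenzenesulfinate
Product: 5 2-[(4-methylphenyl)sulfonylmethyl]cyclohexane-1,3-dione, via 2-(hydroxymethyl)cyclohexane-1,3-dione 4 (not isolated)
Conditions: HCO2H/H2O (1:1), rt
Reagents that add atoms: none
Why: Aldol-type hydroxymethylation of the dione enol at C2 by formaldehyde gives carbinol 4; in aqueous formic acid the enol of 4 ionises its allylic hydroxyl and sulfinate sulfur captures the enol-stabilised cation at CH2 (three-component sulfonylmethylation of 1,3-dicarbonyls, a dehydrative substitution of Mannich type). Capture at the cationic stage by excess sulfinate and precipitation of the sulfone from the acidic aqueous medium should keep a second dione from adding.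

Step 2
Reactants: 5 2-[(4-methylphenyl)sulfonylmethyl]cyclohexane-1,3-dione; 6 2-bromo-N-methoxy-N-methylacetamide; 7 9-O-methylquinine or 9-O-methylquinidine (stoichiometric chiral amine, recovered), where the pseudoenantiomer is chosen to give (2S)-12
Product: 12 (2S)-N-methoxy-N-methyl-4-oxo-2,3,4,5,6,7-hexahydro-1-benzofuran-2-carboxamide, via quinuclidinium bromide 8 (not isolated), via ammonium ylide 9 (not isolated), via 2-methylidenecyclohexane-1,3-dione 10 (not isolated), via betaine 11 (not isolated)
Conditions: 6, 7, MeCN, rt, 16 h; then Cs2CO3, 0 °C; 5 added over 4 h, 0 °C → rt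
Reagents that add atoms: none
Why: Proposed new method: carbonate deprotonates the preformed salt 8 to the amide-stabilised ylide 9 and turns 5 into the transient methylene dione 10 by E1cB loss of sulfinate; the ylide carbon adds to the unsubstituted exocyclic CH2 of the oxa-diene O=C7a–C3a=C3 (C2–C3 bond) to give betaine 11, whose dione enolate oxygen displaces the quinuclidine nitrogen at C2 (O1–C2 bond). The closest known reaction type is the formal [4+1] annulation of pyridinium, sulfonium and ammonium ylides with 2-alkylidene-1,3-diones to fused 2-acyl-2,3-dihydrofurans, together with its enantioselective cinchona-ammonium version on o-quinone methides; new here are the unsubstituted methylene dione released from a sulfone and the transfer of cinchona control to it. The dihydrofuran ring closes 5-exo-tet by intramolecular SN2 with the amine as exocyclic leaving group. C2 is the only new stereocentre: the chiral quinuclidinium fixes it as (R) in 11, either in the face-selective conjugate addition or by base-mediated equilibration of the acidic C2–H followed by faster closure of one epimer, and the invertive closure delivers (2S) in 12. The step needs O- over C-alkylation, which the five-membered ring against a strained spiro-cyclopropane and the U-shaped cyclic enolate should secure. It needs ylide addition to outrun capture of 10 by a second dione enolate, which slow addition of 5 to excess preformed 8 should secure. It needs no S-alkylation of the released sulfinate, which complete quaternisation of 6 before base is added should secure.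

Step 3
Reactants: 13 geraniol
Product: 14 [(2R,3R)-3-methyl-3-(4-methylpent-3-en-1-yl)oxiran-2-yl]methanol
Conditions: Ti(OiPr)4 (5 mol %), D-(−)-diisopropyl tartrate (6 mol %), t-BuOOH, 4 Å MS, CH2Cl2, −20 °C
Reagents that add atoms: tert-butyl hydroperoxide, CC(C)(C)OO
Why: Katsuki–Sharpless asymmetric epoxidation: the titanium tartrate binds the allylic hydroxyl, so only the 2,3-alkene reacts and the remote trisubstituted alkene is left; the D-(−)-tartrate delivers oxygen to the face that gives the (2R,3R)-epoxide, which fixes C4′ directly and C5′ after the inversion of step 6.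

Step 4
Reactants: 14 [(2R,3R)-3-methyl-3-(4-methylpent-3-en-1-yl)oxiran-2-yl]methanol
Product: 15 (2S,3R)-3-methyl-3-(4-methylpent-3-en-1-yl)oxirane-2-carbaldehyde
Conditions: TEMPO (10 mol %), PhI(OAc)2, CH2Cl2, rt
Reagents that add atoms: none
Why: Oxoammonium (TEMPO) oxidation of a primary alcohol stops at the aldehyde and tolerates epoxide and alkene; the oxirane carbon next to the carbonyl should not epimerise because enolisation would place a double bond exocyclic to the three-membered ring.

Step 5
Reactants: 15 (2S,3R)-3-methyl-3-(4-methylpent-3-en-1-yl)oxirane-2-carbaldehyde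
Product: 16 (2R,3R)-2-ethynyl-3-methyl-3-(4-methylpent-3-en-1-yl)oxirane
Conditions: dimethyl (1-diazo-2-oxopropyl)phosphonate, K2CO3, MeOH, 0 °C → rt
Reagents that add atoms: dimethyl (1-diazo-2-oxopropyl)phosphonate, CC(=O)C(=[N+]=[N-])P(=O)(OC)OC
Why: Ohira–Bestmann variant of the Seyferth–Gilbert homologation: methanolysis frees the diazomethylphosphonate anion, which adds to the aldehyde; loss of phosphate and N2 and a 1,2-hydrogen shift give the terminal alkyne, whose new carbon is C2′, and the mild carbonate base should leave the epoxide closed.

Step 6
Reactants: 16 (2R,3R)-2-ethynyl-3-methyl-3-(4-methylpent-3-en-1-yl)oxirane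
Product: 17 (3R,4S)-4,8-dimethylnon-7-en-1-yne-3,4-diol
Conditions: HClO4 (cat.), THF/H2O (3:1), 0 °C → rt
Reagents that add atoms: water, O
Why: Acid-catalysed epoxide hydrolysis of borderline SN2 type: water opens the protonated oxirane at the tertiary carbon C5′ from the rear, while the propargylic carbon C4′ is deactivated by the adjacent sp carbon and keeps its C–O bond; inversion at C5′ turns the trans-epoxide into the anti diol (4′R,5′S) that syn-dihydroxylation of the E-alkene could not give.

Step 7
Reactants: 17 (3R,4S)-4,8-dimethylnon-7-en-1-yne-3,4-diol
Product: 18 (4R,5S)-4-ethynyl-2,2,5-trimethyl-5-(4-methylpent-3-en-1-yl)-1,3-dioxolane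
Conditions: Me2C(OMe)2, camphorsulfonic acid (cat.), CH2Cl2, rt
Reagents that add atoms: 2,2-dimethoxypropane, COC(C)(C)OC
Why: Acid-catalysed transacetalisation closes the isopropylidene acetal over the secondary and tertiary hydroxyls without touching a stereocentre; the acetal withstands organolithium, hydride and enolate chemistry.

Step 8
Reactants: 18 (4R,5S)-4-ethynyl-2,2,5-trimethyl-5-(4-methylpent-3-en-1-yl)-1,3-dioxolane; 12 (2S)-N-methoxy-N-methyl-4-oxo-2,3,4,5,6,7-hexahydro-1-benzofuran-2-carboxamide
Product: 21 (2S)-2-{3-[(4R,5S)-2,2,5-trimethyl-5-(4-methylpent-3-en-1-yl)-1,3-dioxolan-4-yl]prop-2-ynoyl}-3,5,6,7-tetrahydro-1-benzofuran-4(2H)-one, via lithium acetylide 19 (not isolated), via lithium hemiaminal alkoxide 20 (not isolated)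
Conditions: 18 (2 equiv), n-BuLi, THF, −78 °C; then 12, −78 → −40 °C; aq. NH4Cl
Reagents that add atoms: none
Why: Weinreb ketone synthesis with a lithium acetylide: the chelated tetrahedral adduct 20 prevents a second addition and hides the C1′ carbonyl until the quench, so C2–H is not acidified while base is present. The α-oxygenated amide should be more electrophilic than the donor-substituted, fully substituted enone carbonyl C4, and the acetylide is too weak a base to deprotonate C2; excess 18 is recoverable.

Step 9
Reactants: 21 (2S)-2-{3-[(4R,5S)-2,2,5-trimethyl-5-(4-methylpent-3-en-1-yl)-1,3-dioxolan-4-yl]prop-2-ynoyl}-3,5,6,7-tetrahydro-1-benzofuran-4(2H)-one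
Product: 23 (2S)-2-{3-[(4R,5S)-2,2,5-trimethyl-5-(4-methylpent-3-en-1-yl)-1,3-dioxolan-4-yl]propanoyl}-3,5,6,7-tetrahydro-1-benzofuran-4(2H)-one, via (Z)-enone 22 (not isolated)
Conditions: [(Ph3P)CuH]6 (about 3 equiv of hydride), H2O (5 equiv), degassed toluene, rt
Reagents that add atoms: none
Why: Conjugate hydride transfer from the monovalent copper hydride to the ynone and then to enone 22, each copper enolate being protonated at C2′, saturates only the activated C2′–C3′ bond (known conjugate reduction of ynones). The isolated trisubstituted alkene and the oxygen-substituted tetrasubstituted enone are not hydride acceptors, and enolate formation toward C2′ should leave C2 untouched.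

Step 10
Reactants: 23 (2S)-2-{3-[(4R,5S)-2,2,5-trimethyl-5-(4-methylpent-3-en-1-yl)-1,3-dioxolan-4-yl]propanoyl}-3,5,6,7-tetrahydro-1-benzofuran-4(2H)-one
Product: 24 (2S)-2-{(2S)-2-hydroxy-4-[(4R,5S)-2,2,5-trimethyl-5-(4-methylpent-3-en-1-yl)-1,3-dioxolan-4-yl]butan-2-yl}-3,5,6,7-tetrahydro-1-benzofuran-4(2H)-one
Conditions: MeTi(OiPr)3 (2.5 equiv, from ClTi(OiPr)3 and MeLi), Et2O, −30 → 0 °C; aq. NH4F
Reagents that add atoms: methyltitanium triisopropoxide, C[Ti](OC(C)C)(OC(C)C)OC(C)C
Why: Felkin–Anh (polar) 1,2-addition: with the C2–O1 bond anti to the incoming methyl and the C3 methylene beside the carbonyl oxygen, attack past the C2 hydrogen gives (1′S). O1 is a weakly basic vinylogous ester oxygen and the reagent a weak Lewis acid, so no chelate should compete; the reagent is not basic (no enolisation at C2) and does not add to the vinylogous ester.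

Step 11
Reactants: 24 (2S)-2-{(2S)-2-hydroxy-4-[(4R,5S)-2,2,5-trimethyl-5-(4-methylpent-3-en-1-yl)-1,3-dioxolan-4-yl]butan-2-yl}-3,5,6,7-tetrahydro-1-benzofuran-4(2H)-one
Product: 25 (2S)-2-{(2S)-2-(triethylsilyloxy)-4-[(4R,5S)-2,2,5-trimethyl-5-(4-methylpent-3-en-1-yl)-1,3-dioxolan-4-yl]butan-2-yl}-3,5,6,7-tetrahydro-1-benzofuran-4(2H)-one
Conditions: Et3SiOTf, 2,6-lutidine, CH2Cl2, −78 → 0 °C
Reagents that add atoms: triethylsilyl trifluoromethanesulfonate, CC[Si](CC)(CC)OS(=O)(=O)C(F)(F)F
Why: A silyl triflate with a hindered pyridine base silylates even a tertiary carbinol; the ether removes the only acidic proton before enolate formation and comes off together with the acetal at the end.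

Step 12
Reactants: 25 (2S)-2-{(2S)-2-(triethylsilyloxy)-4-[(4R,5S)-2,2,5-trimethyl-5-(4-methylpent-3-en-1-yl)-1,3-dioxolan-4-yl]butan-2-yl}-3,5,6,7-tetrahydro-1-benzofuran-4(2H)-one
Product: 27 (2S,5R)-5-hydroxy-2-{(2S)-2-(triethylsilyloxy)-4-[(4R,5S)-2,2,5-trimethyl-5-(4-methylpent-3-en-1-yl)-1,3-dioxolan-4-yl]butan-2-yl}-3,5,6,7-tetrahydro-1-benzofuran-4(2H)-one, via lithium enolate 26 (not isolated)
Conditions: LDA, THF, −78 °C; then (+)-(camphorsulfonyl)oxaziridine, −78 → −40 °C; aq. NH4Cl
Reagents that add atoms: (+)-(camphorsulfonyl)oxaziridine, CC1(C)[C@@H]2CC[C@]13CS(=O)(=O)N4O[C@@]34C2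
Why: Kinetic deprotonation of a vinylogous ester occurs at the α′ carbon C5 (cross-conjugated enolate 26) and not at the γ carbon C7; oxygen transfer from the N-sulfonyloxaziridine to the enolate carbon (enolate hydroxylation) gives the α-ketol. The enantiopure reagent is to choose the enolate face for (5R) because no substrate stereocentre is near, and it does not epoxidise the isolated alkene.

Step 13
Reactants: 27 (2S,5R)-5-hydroxy-2-{(2S)-2-(triethylsilyloxy)-4-[(4R,5S)-2,2,5-trimethyl-5-(4-methylpent-3-en-1-yl)-1,3-dioxolan-4-yl]butan-2-yl}-3,5,6,7-tetrahydro-1-benzofuran-4(2H)-one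
Product: 28 (2S,5R)-5-hydroxy-2-[(2S,5R,6S)-2,5,6-trihydroxy-6,10-dimethylundec-9-en-2-yl]-3,5,6,7-tetrahydro-1-benzofuran-4(2H)-one
Conditions: AcOH/H2O/THF (3:1:1), 40 °C
Reagents that add atoms: none
Why: Aqueous acetic acid hydrolyses the tertiary triethylsilyl ether and the isopropylidene acetal in one operation; it should be too weak and too poorly nucleophilic to open or exchange the vinylogous ester, dehydrate the tertiary carbinols or protonate the trisubstituted alkene.

## Compound list

1 | cyclohexane-1,3-dione | O=C1CCCC(=O)C1 | starting material
2 | formaldehyde | C=O | starting material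
3 | sodium 4-methylbenzenesulfinate | [Na+].Cc1ccc(cc1)S(=O)[O-] | starting material
4 | 2-(hydroxymethyl)cyclohexane-1,3-dione (not isolated) | OCC1C(=O)CCCC1=O | intermediate
5 | 2-[(4-methylphenyl)sulfonylmethyl]cyclohexane-1,3-dione | Cc1ccc(cc1)S(=O)(=O)CC1C(=O)CCCC1=O | intermediate
6 | 2-bromo-N-methoxy-N-methylacetamide | CON(C)C(=O)CBr | starting material
7 | 9-O-methylquinine or 9-O-methylquinidine (one pseudoenantiomer; the alkaloid unit is drawn without stereodescriptors here and in 8, 9 and 11) | COc1ccc2nccc(C(OC)C3CC4CCN3CC4C=C)c2c1 | starting material
8 | N-[2-(methoxy(methyl)amino)-2-oxoethyl]-9-O-methylquininium or -quinidinium bromide, quaternised at the quinuclidine nitrogen (not isolated) | COc1ccc2nccc(C(OC)C3CC4CC[N+]3(CC(=O)N(C)OC)CC4C=C)c2c1.[Br-] | intermediate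
9 | ammonium ylide of 8, carbanion at the amide α-carbon (not isolated) | COc1ccc2nccc(C(OC)C3CC4CC[N+]3([CH-]C(=O)N(C)OC)CC4C=C)c2c1 | intermediate
10 | 2-methylidenecyclohexane-1,3-dione (not isolated) | C=C1C(=O)CCCC1=O | intermediate
11 | betaine: the ylide carbon, now (R)-configured, bonded to the CH2 of the 3-oxocyclohex-1-en-1-olate unit (not isolated) | COc1ccc2nccc(C(OC)C3CC4CC[N+]3([C@H](CC5=C([O-])CCCC5=O)C(=O)N(C)OC)CC4C=C)c2c1 | intermediate
12 | (2S)-N-methoxy-N-methyl-4-oxo-2,3,4,5,6,7-hexahydro-1-benzofuran-2-carboxamide | CON(C)C(=O)[C@@H]1CC2=C(CCCC2=O)O1 | intermediate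
13 | geraniol, (2E)-3,7-dimethylocta-2,6-dien-1-ol | CC(C)=CCC/C(C)=C/CO | starting material
14 | [(2R,3R)-3-methyl-3-(4-methylpent-3-en-1-yl)oxiran-2-yl]methanol | CC(C)=CCC[C@@]1(C)O[C@@H]1CO | intermediate
15 | (2S,3R)-3-methyl-3-(4-methylpent-3-en-1-yl)oxirane-2-carbaldehyde | CC(C)=CCC[C@@]1(C)O[C@@H]1C=O | intermediate
16 | (2R,3R)-2-ethynyl-3-methyl-3-(4-methylpent-3-en-1-yl)oxirane | CC(C)=CCC[C@@]1(C)O[C@@H]1C#C | intermediate
17 | (3R,4S)-4,8-dimethylnon-7-en-1-yne-3,4-diol | CC(C)=CCC[C@](C)(O)[C@H](O)C#C | intermediate
18 | (4R,5S)-4-ethynyl-2,2,5-trimethyl-5-(4-methylpent-3-en-1-yl)-1,3-dioxolane | CC(C)=CCC[C@]1(C)OC(C)(C)O[C@@H]1C#C | intermediate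
19 | lithium acetylide of 18 (not isolated) | CC(C)=CCC[C@]1(C)OC(C)(C)O[C@@H]1C#[C-].[Li+] | intermediate
20 | lithium alkoxide of the N-methoxy-N-methyl hemiaminal from 19 and 12, aminal carbon undefined (not isolated) | CC(C)=CCC[C@]1(C)OC(C)(C)O[C@@H]1C#CC([O-])(N(C)OC)[C@@H]2CC3=C(CCCC3=O)O2.[Li+] | intermediate
21 | (2S)-2-{3-[(4R,5S)-2,2,5-trimethyl-5-(4-methylpent-3-en-1-yl)-1,3-dioxolan-4-yl]prop-2-ynoyl}-3,5,6,7-tetrahydro-1-benzofuran-4(2H)-one | CC(C)=CCC[C@]1(C)OC(C)(C)O[C@@H]1C#CC(=O)[C@@H]2CC3=C(CCCC3=O)O2 | intermediate
22 | (2S)-2-{(2Z)-3-[(4R,5S)-2,2,5-trimethyl-5-(4-methylpent-3-en-1-yl)-1,3-dioxolan-4-yl]prop-2-enoyl}-3,5,6,7-tetrahydro-1-benzofuran-4(2H)-one (not isolated) | CC(C)=CCC[C@]1(C)OC(C)(C)O[C@@H]1/C=C\C(=O)[C@@H]2CC3=C(CCCC3=O)O2 | intermediate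
23 | (2S)-2-{3-[(4R,5S)-2,2,5-trimethyl-5-(4-methylpent-3-en-1-yl)-1,3-dioxolan-4-yl]propanoyl}-3,5,6,7-tetrahydro-1-benzofuran-4(2H)-one | CC(C)=CCC[C@]1(C)OC(C)(C)O[C@@H]1CCC(=O)[C@@H]2CC3=C(CCCC3=O)O2 | intermediate
24 | (2S)-2-{(2S)-2-hydroxy-4-[(4R,5S)-2,2,5-trimethyl-5-(4-methylpent-3-en-1-yl)-1,3-dioxolan-4-yl]butan-2-yl}-3,5,6,7-tetrahydro-1-benzofuran-4(2H)-one | CC(C)=CCC[C@]1(C)OC(C)(C)O[C@@H]1CC[C@](C)(O)[C@@H]2CC3=C(CCCC3=O)O2 | intermediate
25 | (2S)-2-{(2S)-2-(triethylsilyloxy)-4-[(4R,5S)-2,2,5-trimethyl-5-(4-methylpent-3-en-1-yl)-1,3-dioxolan-4-yl]butan-2-yl}-3,5,6,7-tetrahydro-1-benzofuran-4(2H)-one | CC(C)=CCC[C@]1(C)OC(C)(C)O[C@@H]1CC[C@](C)(O[Si](CC)(CC)CC)[C@@H]2CC3=C(CCCC3=O)O2 | intermediate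
26 | lithium C4(O)=C5 enolate of 25 (not isolated) | CC(C)=CCC[C@]1(C)OC(C)(C)O[C@@H]1CC[C@](C)(O[Si](CC)(CC)CC)[C@@H]2CC3=C(CCC=C3[O-])O2.[Li+] | intermediate
27 | (2S,5R)-5-hydroxy-2-{(2S)-2-(triethylsilyloxy)-4-[(4R,5S)-2,2,5-trimethyl-5-(4-methylpent-3-en-1-yl)-1,3-dioxolan-4-yl]butan-2-yl}-3,5,6,7-tetrahydro-1-benzofuran-4(2H)-one | CC(C)=CCC[C@]1(C)OC(C)(C)O[C@@H]1CC[C@](C)(O[Si](CC)(CC)CC)[C@@H]2CC3=C(CC[C@@H](O)C3=O)O2 | intermediate
28 | (2S,5R)-5-hydroxy-2-[(2S,5R,6S)-2,5,6-trihydroxy-6,10-dimethylundec-9-en-2-yl]-3,5,6,7-tetrahydro-1-benzofuran-4(2H)-one | CC(C)=CCC[C@](C)(O)[C@H](O)CC[C@](C)(O)[C@@H]1CC2=C(CC[C@@H](O)C2=O)O1 | target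

## Step count and least certain steps

Total: 13 steps. Longest linear sequence: 11 steps (13 to 28, steps 3 to 13). The bicyclic half (1 to 12) takes 2 steps and joins at step 8.

**Step 2 (key step, proposed new method).** Several processes could defeat it. The methylene dione may self-condense or be captured by a second dione enolate faster than by the dilute ylide. The betaine may close at carbon to a spiro-cyclopropane. The ammonium salt may alkylate sulfinate or dione enolate. Facial discrimination may be poor because the acceptor has no substituent at C3 to interact with the cinchona framework. The fallback uses known chemistry, sets out from 1 and comes back at 12. Tandem conjugate addition and O-alkylation of 1 with ethyl 2,3-dibromopropanoate (K2CO3, acetone, via ethyl 2-bromoacrylate formed in situ) should give racemic ethyl 4-oxo-2,3,4,5,6,7-hexahydro-1-benzofuran-2-carboxylate F1. Lipase-catalysed enantioselective hydrolysis (or classical resolution of the acid with 1-phenylethylamine) then gives (2S)-4-oxo-2,3,4,5,6,7-hexahydro-1-benzofuran-2-carboxylic acid F2. Coupling of F2 with MeNHOMe·HCl (EDC, HOBt, i-Pr2NEt) gives 12.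

**Step 12.** Oxygen transfer to a cyclic trisubstituted enolate is controlled by the reagent alone, so face selection may be insufficient. Proton exchange to the γ-dienolate may also erode regioselectivity. The fallback sets out from 25 and comes back at 27. Hydroxylation with achiral 3-phenyl-2-(phenylsulfonyl)oxaziridine gives both C5 epimers. 27 is separated by preparative HPLC from the (5S)-epimer F3. F3 is recycled by Mitsunobu inversion (4-nitrobenzoic acid, PPh3, DIAD) to the (5R)-4-nitrobenzoate F4, and brief methanolysis (K2CO3, MeOH, 0 °C) returns 27.

**Step 9.** The γ-alkoxy ynone may isomerise under the basic copper hydroxide species, C2 may epimerise in ynone or ketone, or the second hydride transfer may stall at the enone. The fallback sets out from 21 and comes back at 24. Methyl addition is done first (MeTi(OiPr)3, as in step 10), so the acidifying carbonyl disappears at once, giving the propargylic carbinol (2S)-2-{(2S)-2-hydroxy-4-[(4R,5S)-2,2,5-trimethyl-5-(4-methylpent-3-en-1-yl)-1,3-dioxolan-4-yl]but-3-yn-2-yl}-3,5,6,7-tetrahydro-1-benzofuran-4(2H)-one F5. The alkyne is then saturated with H2 over RhCl(PPh3)3 (benzene/EtOH), a catalyst expected to leave the trisubstituted alkene and the tetrasubstituted enone alone, to give 24. This bypasses 23.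

**Step 10.** Facial selectivity may be poor, or the chelated mode may dominate and give the (1′R) epimer. The fallback reverses the order of the two carbon nucleophiles, so that the chelated mode of attack now leads to the right configuration. It sets out from 12 and comes back at 24. MeMgBr (THF, −78 °C) converts 12 into the methyl ketone (2S)-2-acetyl-3,5,6,7-tetrahydro-1-benzofuran-4(2H)-one F6. The alkynylmagnesium bromide from 18 is added to F6 in CH2Cl2 with MgBr2·OEt2 to favour the chelate, giving the propargylic carbinol F5 described under step 9. Hydrogenation over RhCl(PPh3)3 gives 24.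

## Further compounds

F1 | step 2 | ethyl 4-oxo-2,3,4,5,6,7-hexahydro-1-benzofuran-2-carboxylate (racemic) | CCOC(=O)C1CC2=C(CCCC2=O)O1
F2 | step 2 | (2S)-4-oxo-2,3,4,5,6,7-hexahydro-1-benzofuran-2-carboxylic acid | OC(=O)[C@@H]1CC2=C(CCCC2=O)O1
F3 | step 12 | (2S,5S)-5-hydroxy-2-{(2S)-2-(triethylsilyloxy)-4-[(4R,5S)-2,2,5-trimethyl-5-(4-methylpent-3-en-1-yl)-1,3-dioxolan-4-yl]butan-2-yl}-3,5,6,7-tetrahydro-1-benzofuran-4(2H)-one (C5 epimer of 27) | CC(C)=CCC[C@]1(C)OC(C)(C)O[C@@H]1CC[C@](C)(O[Si](CC)(CC)CC)[C@@H]2CC3=C(CC[C@H](O)C3=O)O2
F4 | step 12 | (5R)-4-nitrobenzoate of 27 | CC(C)=CCC[C@]1(C)OC(C)(C)O[C@@H]1CC[C@](C)(O[Si](CC)(CC)CC)[C@@H]2CC3=C(CC[C@@H](OC(=O)c4ccc(cc4)[N+](=O)[O-])C3=O)O2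
F5 | step 9 | (2S)-2-{(2S)-2-hydroxy-4-[(4R,5S)-2,2,5-trimethyl-5-(4-methylpent-3-en-1-yl)-1,3-dioxolan-4-yl]but-3-yn-2-yl}-3,5,6,7-tetrahydro-1-benzofuran-4(2H)-one | CC(C)=CCC[C@]1(C)OC(C)(C)O[C@@H]1C#C[C@](C)(O)[C@@H]2CC3=C(CCCC3=O)O2
F6 | step 10 | (2S)-2-acetyl-3,5,6,7-tetrahydro-1-benzofuran-4(2H)-one | CC(=O)[C@@H]1CC2=C(CCCC2=O)O1
A1 | alternative 1 | open-chain alkynyl hydroxy aldehyde: C2 carbinol, C3a≡C7a alkyne, C5 tert-butyldimethylsilyl ether, C4 aldehyde, C1′ triethylsilyl ether, C4′/C5′ acetonide | CC(C)=CCC[C@]1(C)OC(C)(C)O[C@@H]1CC[C@](C)(O[Si](CC)(CC)CC)[C@@H](O)CC#CCC[C@@H](O[Si](C)(C)C(C)(C)C)C=O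
A2 | alternative 1 | bicyclic C4 carbinol (C4 epimers), C5 tert-butyldimethylsilyl ether, C1′ triethylsilyl ether, C4′/C5′ acetonide | CC(C)=CCC[C@]1(C)OC(C)(C)O[C@@H]1CC[C@](C)(O[Si](CC)(CC)CC)[C@@H]2CC3=C(CC[C@@H](O[Si](C)(C)C(C)(C)C)C3O)O2
A3 | alternative 2 | side-chain aldehyde with C3 as formyl carbon on C2 and the C2/C1′ and C4′/C5′ diols as acetonides | CC(C)=CCC[C@]1(C)OC(C)(C)O[C@@H]1CC[C@]2(C)OC(C)(C)O[C@H]2C=O
A4 | alternative 2 | 5-deoxy target, (2S)-2-[(2S,5R,6S)-2,5,6-trihydroxy-6,10-dimethylundec-9-en-2-yl]-3,5,6,7-tetrahydro-1-benzofuran-4(2H)-one | CC(C)=CCC[C@](C)(O)[C@H](O)CC[C@](C)(O)[C@@H]1CC2=C(CCCC2=O)O1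
A5 | alternative 3 | 1-ethenylspiro[2.5]octane-4,8-dione (racemic) | C=CC1CC12C(=O)CCCC2=O
A6 | alternative 3 | (2S)-2-ethenyl-3,5,6,7-tetrahydro-1-benzofuran-4(2H)-one | C=C[C@@H]1CC2=C(CCCC2=O)O1
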